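We want the target standing after 15 h in three flasks that differ in their charge of coupling partner.

| flask | substrate | coupling partner | remark | time |
|---|---|---|---|---|
| red | 0.43 M | 0.39 M | run made earlier |  |
| green | 0.43 M | 1.5 M | run made earlier |  |
| summer | 0.43 M | 0.500 M |  | 15 h |
| winter | 0.43 M | 1.00 M |  | 15 h |
| spring | 0.43 M | 2.00 M |  | 15 h |

- red (time / h: target / %, substrate / %): 0.500: 0, 78; 1.33: 2, 49; 2.50: 8, 26; 4.00: 10, 13; 6.00: 13, 5; 8.00: 16, 5
- green (time / h: target / %, substrate / %): 1.33: 7, 51; 2.50: 19, 28; 4.00: 33, 15; 5.00: 37, 9; 6.00: 40, 1; 8.00: 40, 4

(each reading ± 2 percentage points)

- "hardly changes" means that all values lie within two and a half points (for a concentration: within two and a half percent of the largest)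

- amount of target at the end, in percent of the substrate charged for summer, winter, spring, in this order
- how the row runs (rises all the way / hardly changes / falls, then rises / falls all the way / rises, then falls)

The two runs show where the partner acts. Substrate falls alike in both, 49% in red and 51% in green at 1.33 h, although green holds 3.85 times the partner. Yet at 8.00 h red has 16% of target and green 40%. Red shows 0% of target at 0.500 h, so we suppose a passing intermediate, and we suppose that the partner captures it in competition with a loss route.

If capture goes with the partner's concentration and loss does not, one dimensionless number folds in the givens. This capture number, a selectivity factor, counts captures per loss: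

capture number = partner charged / K

yield = capture number / (1 + capture number)

Here K is the half-yield concentration, the partner concentration at which capture and loss run level. Taking the target readings at 8.00 h as yields, red gives 2.05 M and green 2.25 M, so we take 2.15 M.

Was one number enough? This K returns 15.4% for red and 41.1% for green, each within 2 percentage points of its reading; as K was made from these same two readings, this shows that the two runs can share one K, and no more. Charged partner is not quite the partner met, though: if each target takes one partner, red had spent 17.6% of its charge.

Substrate's half-life reads near 1.33 h, and 15 h is ten times that, while green's target stands at 40% at 6.00 h and 40% at 8.00 h. So we read the end yields straight from the formula: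

summer 18.9%, winter 31.8%, spring 48.2%

The forecast gives 19%, 31% and 48%, rises all the way, “rising with diminishing gain”, its winter point 0.80 points below ours.

The flasks give 19.8%, 33.4% and 50.6%: rises all the way.

    intermediate B ⇌ intermediate C (K = 0.136, k = 0.00254 /s)
    substrate → intermediate A (k = 1.41 × 10⁻⁴ /s)
    intermediate C → target (k = 0.00289 /s)
    coupling partner + intermediate A → intermediate B (k = 2.00 × 10⁻⁴ /M/s)
    intermediate A → side product (k = 3.68 × 10⁻⁴ /s)

Spring's capture number is 0.931, and at 15.0 h spring holds 50.6% of target beside 49.3% of side product, a ratio of 1.03. In summer the inverse of the capture number is 4.30, and the flask's own comparison is the rate at which intermediate A passes to side product over the rate at which the coupling partner takes it: loss is faster, by 3.9 times at 1.37 h and 4.4 times at 15.0 h.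

The data are simulated from invented constants; the scatter is artificial.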